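**Retrosynthetic overview**

1. The target is a proteracacinidin: an upper (2S,3R,4S)-4-arylflavan-3-ol whose C4 is bonded to C6 of a lower (2R,3S,4R)-flavan-3,4-diol, both units all-trans (flavan numbering O1, C2, C3, C4, C4a, C5–C8, C8a).
2. Key disconnection: upper ring C is cut across C3–C4 and O1–C2 in a hetero-[4+2] sense. This gives an o-quinone methide O1=C8a–C4a=C4, whose C4 carries the whole lower unit, and (E)-2-[4-(benzyloxy)phenyl]ethenyl acetate as the C2=C3 partner.
3. Enabling feature: in the upper unit O1 sits on C8a, ortho to C4a, and C4 is a doubly benzylic methine flanked by that oxygen, by the para 7-oxygen of upper ring A and by the ortho 7-oxygen of lower ring A. A 2-hydroxybenzhydrol at C4 therefore ionises under mild acid to exactly this heterodiene, and the 4-oxygenated ring B polarises the C2=C3 partner so that C3 bonds to C4.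
4. The 2-hydroxybenzhydrol comes from the C6-lithiated lower unit and 3,4-bis(benzyloxy)-2-hydroxybenzaldehyde. The lower unit comes from a 5'-bromo chalcone by Juliá–Colonna epoxidation, acid ring closure and hydride reduction.
5. Ring order: lower ring C (step 6), then upper ring C (step 13); rings A and B are bought as arenes. Deacetylation, desilylation and hydrogenolysis finish the route.

Key step: step 13

Remark (assumption): the chiral Brønsted acid of step 13 is written as its (R)-antipode by analogy with related o-quinone methide cycloadditions. Which antipode delivers the (2S,3R,4S) upper unit is to be fixed on a model 2-hydroxybenzhydrol, and the other antipode is used if the model requires it.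

**Route**

Step 1
Reactants: 1 1-(2,3,4-trihydroxyphenyl)ethan-1-one (gallacetophenone)
Product: 2 1-[3,4-bis(benzyloxy)-2-hydroxyphenyl]ethan-1-one
Conditions: BnBr (2.1 equiv), K2CO3 (2.2 equiv), acetone, reflux
Reagents that add atoms: benzyl bromide, BrCc1ccccc1
Why: Williamson etherification; the 2-hydroxyl is locked in a hydrogen bond to the ketone carbonyl and should stay free while the two more acidic, accessible hydroxyls are benzylated.

Step 2
Reactants: 2 1-[3,4-bis(benzyloxy)-2-hydroxyphenyl]ethan-1-one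
Product: 3 1-[3,4-bis(benzyloxy)-5-bromo-2-hydroxyphenyl]ethan-1-one
Conditions: NBS (1.05 equiv), MeCN, 0 °C to rt
Reagents that add atoms: N-bromosuccinimide, BrN1C(=O)CCC1=O
Why: Electrophilic aromatic bromination; the free phenol directs to its para position (C5, the future C6 of lower ring A), which is also meta to the acyl group, so the site of the later interflavanyl bond is fixed without ambiguity.

Step 3
Reactants: 3 1-[3,4-bis(benzyloxy)-5-bromo-2-hydroxyphenyl]ethan-1-one
Product: 4 1-[3,4-bis(benzyloxy)-5-bromo-2-(methoxymethoxy)phenyl]ethan-1-one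
Conditions: NaH, MOMCl, DMF, 0 °C to rt
Reagents that add atoms: chloromethyl methyl ether, COCCl
Why: O-alkylation of the sodium phenoxide; the MOM ether masks the phenol during the basic steps 4 and 5 and is removed by acid together with ring closure in step 6.

Step 4
Reactants: 4 1-[3,4-bis(benzyloxy)-5-bromo-2-(methoxymethoxy)phenyl]ethan-1-one; 5 4-(benzyloxy)benzaldehyde
Product: 6 (E)-1-[3,4-bis(benzyloxy)-5-bromo-2-(methoxymethoxy)phenyl]-3-[4-(benzyloxy)phenyl]prop-2-en-1-one
Conditions: KOH, EtOH/THF, rt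
Reagents that add atoms: none
Why: Claisen–Schmidt aldol condensation; the aldehyde cannot enolise and E1cB dehydration should give the (E)-chalcone.

Step 5
Reactants: 6 (E)-chalcone
Product: 7 [3,4-bis(benzyloxy)-5-bromo-2-(methoxymethoxy)phenyl]{(2R,3S)-3-[4-(benzyloxy)phenyl]oxiran-2-yl}methanone
Conditions: poly-L-leucine, urea–hydrogen peroxide, DBU, THF, rt
Reagents that add atoms: urea–hydrogen peroxide, OO.NC(N)=O
Why: Juliá–Colonna epoxidation (polypeptide-mediated Weitz–Scheffer epoxidation); hydroperoxide adds to the enone held at the helix terminus of poly-L-leucine, which should set both oxirane centers as the trans-(2R,3S) isomer.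

Step 6
Reactants: 7 (2R,3S)-epoxy ketone
Product: 9 (2R,3R)-7,8-bis(benzyloxy)-2-[4-(benzyloxy)phenyl]-6-bromo-3-hydroxychroman-4-one (2,3-trans-dihydroflavonol), via free-phenol epoxy ketone 8 (not isolated)
Conditions: conc. HCl, MeOH/THF, 50 °C
Reagents that add atoms: none
Why: Acidic acetal cleavage frees the phenol, which opens the protonated oxirane at the benzylic carbon (6-endo, favoured by the 4-benzyloxyphenyl group); C3 keeps the configuration from step 5 and C2 is formed with inversion at the benzylic oxirane carbon, which from the trans-epoxide gives the 2,3-trans ring.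

Step 7
Reactants: 9 (2R,3R)-dihydroflavonol
Product: 10 (2R,3S,4R)-7,8-bis(benzyloxy)-2-[4-(benzyloxy)phenyl]-6-bromochroman-3,4-diol (2,3-trans-3,4-trans)
Conditions: NaBH4, MeOH/THF, 0 °C
Reagents that add atoms: none
Why: Hydride reduction of the 4-ketone; axial attack on the half-chair with equatorial 2-aryl and 3-hydroxyl groups should give the equatorial 4-alcohol, that is the 3,4-trans diol.

Step 8
Reactants: 10 (2R,3S,4R)-diol
Product: 11 3,4-O-(1,1,3,3-tetraisopropyldisiloxane-1,3-diyl) derivative of 10 (lower-unit bromide)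
Conditions: 1,3-dichloro-1,1,3,3-tetraisopropyldisiloxane, imidazole, DMF, rt
Reagents that add atoms: 1,3-dichloro-1,1,3,3-tetraisopropyldisiloxane, CC(C)[Si](Cl)(C(C)C)O[Si](Cl)(C(C)C)C(C)C
Why: Silylation; the disiloxane bridges the trans-diequatorial 3,4-diol as a seven-membered ring that tolerates organolithium and catalytic acid and is removed by fluoride.

Step 9
Reactants: 12 2,3,4-trihydroxybenzaldehyde
Product: 13 3,4-bis(benzyloxy)-2-hydroxybenzaldehyde
Conditions: BnBr (2.1 equiv), K2CO3 (2.2 equiv), DMF, rt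
Reagents that add atoms: benzyl bromide, BrCc1ccccc1
Why: Williamson etherification with the same selectivity as in step 1, the 2-hydroxyl being chelated to the aldehyde.

Step 10
Reactants: 14 1-(benzyloxy)-4-ethynylbenzene
Product: 16 potassium {(E)-2-[4-(benzyloxy)phenyl]ethenyl}trifluoroborate, via (E)-alkenyl pinacol boronate 15 (not isolated)
Conditions: pinacolborane, Cp2Zr(H)Cl (5 mol %), Et3N (10 mol %), 60 °C; then KHF2, MeOH/H2O, rt
Reagents that add atoms: pinacolborane, [H]B1OC(C)(C)C(C)(C)O1; potassium hydrogen difluoride, [K+].F[H-]F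
Why: Zirconium-catalysed syn hydroboration of the terminal alkyne places boron on the terminal carbon with (E)-geometry, and exchange of pinacol for fluoride gives the stable trifluoroborate.

Step 11
Reactants: 16 potassium (E)-alkenyltrifluoroborate
Product: 17 (E)-2-[4-(benzyloxy)phenyl]ethenyl acetate
Conditions: AcOH, CuBr (10 mol %), DMAP (20 mol %), 4 Å molecular sieves, O2 (1 atm), MeCN, 60 °C
Reagents that add atoms: acetic acid, CC(=O)O
Why: Copper-catalysed oxidative C–O coupling (Chan–Lam type) of an alkenyltrifluoroborate with a carboxylic acid; the enol ester should form with retention of the (E)-geometry.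

Step 12
Reactants: 11 lower-unit bromide; 13 3,4-bis(benzyloxy)-2-hydroxybenzaldehyde
Product: 20 [3,4-bis(benzyloxy)-2-hydroxyphenyl](lower-unit C6-yl)methanol (11 with Br replaced by the diarylcarbinol; both carbinol epimers), via aryllithium 18 (not isolated), via sodium phenoxide 19 (not isolated)
Conditions: 11, n-BuLi (1.05 equiv), THF, −78 °C; separately 13, NaH (1.0 equiv), THF, 0 °C; phenoxide added at −78 °C, then to −20 °C; aq. NH4Cl
Reagents that add atoms: none
Why: Bromine–lithium exchange followed by 1,2-addition of the aryllithium to the aldehyde, whose phenol is masked as its phenoxide; the new carbinol center forms without control, which is of no consequence because it becomes trigonal in step 13.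

Step 13
Reactants: 20 2-hydroxybenzhydrol; 17 (E)-2-[4-(benzyloxy)phenyl]ethenyl acetate
Product: 22 3-O-acetyl-hexa-O-benzyl-3,4-O-disiloxanediyl derivative of 25 (upper ring C closed; upper unit 2,3-trans-3,4-trans with the absolute sense of the target), via o-quinone methide 21 (not isolated)
Conditions: 17 (3 equiv), (R)-N-triflylphosphoramide of 3,3'-bis(2,4,6-triisopropylphenyl)-1,1'-bi-2-naphthol (10 mol %), 4 Å molecular sieves, CH2Cl2, −20 °C to rt
Reagents that add atoms: none
Why: Proposed new method: the acid dehydrates the 2-hydroxybenzhydrol to the (E)-o-quinone methide 21, held as a hydrogen-bonded ion pair by the chiral phosphoramide, and the enol acetate adds across O1=C8a–C4a=C4 in an asynchronous inverse-electron-demand hetero-Diels–Alder reaction in which the C3–C4 bond leads and the O1–C2 bond follows; the closest known reaction type is the chiral N-triflylphosphoramide- or phosphoric acid-catalysed [4+2] cycloaddition of in situ formed o-quinone methides with styrenes and anethole-type alkenes, which gives 2,4-cis-flavans. The pyran ring (upper ring C) is closed in an intermolecular [4+2] mode. C2 and C3 should come out trans because the (E)-geometry of 17 is transferred suprafacially; C4 should come out cis to the C2 aryl group and trans to the acetate through the aryl-endo transition state on the (E)-quinone methide, which is also the all-equatorial arrangement; the absolute sense of all three centers is set by the face of 21 that the catalyst leaves open, the remote lower-unit stereocenters exerting no meaningful bias. The step needs regioselectivity (C3 to C4, C2 to O1), and this is secured by the 4-benzyloxyphenyl group, which makes the acetoxy-bearing carbon the nucleophilic terminus and stabilises positive charge at C2 far better than the weakly donating acetoxy group could at C3. It also needs chemoselective ionisation, which is secured because only the doubly benzylic carbinol flanked by the ortho-hydroxyl and para-benzyloxy groups forms a quinone methide under these conditions, the silyl-bridged benzylic C4–O of the lower unit being much less labile.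

Step 14
Reactants: 22 cycloadduct acetate
Product: 23 hexa-O-benzyl-3,4-O-disiloxanediyl derivative of 25 with free upper 3-hydroxyl
Conditions: K2CO3 (cat.), MeOH/THF, rt
Reagents that add atoms: none
Why: Base-catalysed transesterification (methanolysis) should remove the acetate without touching the benzyl ethers or the disiloxane.

Step 15
Reactants: 23 disiloxane-protected alcohol
Product: 24 hexa-O-benzyl ether of 25 (7,8,4'-O-benzyl on both units; all alcohols free)
Conditions: TBAF (2.5 equiv), AcOH (2.5 equiv), THF, 0 °C to rt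
Reagents that add atoms: none
Why: Fluoride cleaves both Si–O bonds; buffering with acetic acid keeps the medium near neutral so that the benzylic 4-oxygen of the lower unit is not exposed to strong base or acid.

Step 16
Reactants: 24 hexa-O-benzyl ether
Product: 25 target, (2R,3S,4R)-2-(4-hydroxyphenyl)-6-[(2S,3R,4S)-3,7,8-trihydroxy-2-(4-hydroxyphenyl)chroman-4-yl]chroman-3,4,7,8-tetrol
Conditions: H2 (1 atm), Pd(OH)2/C, EtOAc/MeOH, rt
Reagents that add atoms: none
Why: Hydrogenolysis of the six aryl benzyl ethers; the ring C ether bonds, the C4–aryl bond and the 4-hydroxyl of the 5-deoxy 7,8-dioxygenated lower unit are expected to survive neutral conditions, and the product is obtained by filtration and evaporation.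

**Compound list**

1 | 1-(2,3,4-trihydroxyphenyl)ethan-1-one | CC(=O)c1ccc(O)c(O)c1O | starting material
2 | 1-[3,4-bis(benzyloxy)-2-hydroxyphenyl]ethan-1-one | CC(=O)c1ccc(OCc2ccccc2)c(OCc2ccccc2)c1O | intermediate
3 | 1-[3,4-bis(benzyloxy)-5-bromo-2-hydroxyphenyl]ethan-1-one | CC(=O)c1cc(Br)c(OCc2ccccc2)c(OCc2ccccc2)c1O | intermediate
4 | 1-[3,4-bis(benzyloxy)-5-bromo-2-(methoxymethoxy)phenyl]ethan-1-one | COCOc1c(C(C)=O)cc(Br)c(OCc2ccccc2)c1OCc3ccccc3 | intermediate
5 | 4-(benzyloxy)benzaldehyde | O=Cc1ccc(OCc2ccccc2)cc1 | starting material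
6 | (E)-1-[3,4-bis(benzyloxy)-5-bromo-2-(methoxymethoxy)phenyl]-3-[4-(benzyloxy)phenyl]prop-2-en-1-one | COCOc1c(C(=O)/C=C/c2ccc(OCc3ccccc3)cc2)cc(Br)c(OCc4ccccc4)c1OCc5ccccc5 | intermediate
7 | [3,4-bis(benzyloxy)-5-bromo-2-(methoxymethoxy)phenyl]{(2R,3S)-3-[4-(benzyloxy)phenyl]oxiran-2-yl}methanone | COCOc1c(C(=O)[C@@H]2O[C@H]2c3ccc(OCc4ccccc4)cc3)cc(Br)c(OCc5ccccc5)c1OCc6ccccc6 | intermediate
8 | [3,4-bis(benzyloxy)-5-bromo-2-hydroxyphenyl]{(2R,3S)-3-[4-(benzyloxy)phenyl]oxiran-2-yl}methanone | Oc1c(C(=O)[C@@H]2O[C@H]2c3ccc(OCc4ccccc4)cc3)cc(Br)c(OCc5ccccc5)c1OCc6ccccc6 | intermediate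
9 | (2R,3R)-7,8-bis(benzyloxy)-2-[4-(benzyloxy)phenyl]-6-bromo-3-hydroxychroman-4-one | O(Cc6ccccc6)c1ccc([C@H]2Oc3c(cc(Br)c(OCc6ccccc6)c3OCc6ccccc6)C(=O)[C@@H]2O)cc1 | intermediate
10 | (2R,3S,4R)-7,8-bis(benzyloxy)-2-[4-(benzyloxy)phenyl]-6-bromochroman-3,4-diol | O(Cc6ccccc6)c1ccc([C@H]2Oc3c(cc(Br)c(OCc6ccccc6)c3OCc6ccccc6)[C@@H](O)[C@@H]2O)cc1 | intermediate
11 | 3,4-O-(1,1,3,3-tetraisopropyldisiloxane-1,3-diyl) derivative of 10 | O(Cc6ccccc6)c1ccc([C@H]2Oc3c(cc(Br)c(OCc6ccccc6)c3OCc6ccccc6)[C@@H](O[Si](C(C)C)(C(C)C)O[Si]7(C(C)C)C(C)C)[C@@H]2O7)cc1 | intermediate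
12 | 2,3,4-trihydroxybenzaldehyde | O=Cc1ccc(O)c(O)c1O | starting material
13 | 3,4-bis(benzyloxy)-2-hydroxybenzaldehyde | O=Cc1ccc(OCc2ccccc2)c(OCc2ccccc2)c1O | intermediate
14 | 1-(benzyloxy)-4-ethynylbenzene | C#Cc1ccc(OCc2ccccc2)cc1 | starting material
15 | 2-{(E)-2-[4-(benzyloxy)phenyl]ethenyl}-4,4,5,5-tetramethyl-1,3,2-dioxaborolane | CC1(C)OB(/C=C/c2ccc(OCc3ccccc3)cc2)OC1(C)C | intermediate
16 | potassium {(E)-2-[4-(benzyloxy)phenyl]ethenyl}trifluoroborate | [K+].F[B-](F)(F)/C=C/c1ccc(OCc2ccccc2)cc1 | intermediate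
17 | (E)-2-[4-(benzyloxy)phenyl]ethenyl acetate | CC(=O)O/C=C/c1ccc(OCc2ccccc2)cc1 | intermediate
18 | C6-lithio derivative of 11 (Br replaced by Li) | O(Cc6ccccc6)c1ccc([C@H]2Oc3c(cc([Li])c(OCc6ccccc6)c3OCc6ccccc6)[C@@H](O[Si](C(C)C)(C(C)C)O[Si]7(C(C)C)C(C)C)[C@@H]2O7)cc1 | intermediate
19 | sodium 2,3-bis(benzyloxy)-6-formylphenolate | [Na+].[O-]c1c(C=O)ccc(OCc2ccccc2)c1OCc3ccccc3 | intermediate
20 | [3,4-bis(benzyloxy)-2-hydroxyphenyl](lower-unit C6-yl)methanol, both carbinol epimers | O(Cc6ccccc6)c1ccc([C@H]2Oc3c(cc(C(O)c4ccc(OCc6ccccc6)c(OCc6ccccc6)c4O)c(OCc6ccccc6)c3OCc6ccccc6)[C@@H](O[Si](C(C)C)(C(C)C)O[Si]7(C(C)C)C(C)C)[C@@H]2O7)cc1 | intermediate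
21 | (E)-2,3-bis(benzyloxy)-6-[(lower-unit C6-yl)methylidene]cyclohexa-2,4-dien-1-one (o-quinone methide) | O(Cc6ccccc6)c1ccc([C@H]2Oc3c(cc(/C=C4\C=CC(OCc6ccccc6)=C(OCc6ccccc6)C4=O)c(OCc6ccccc6)c3OCc6ccccc6)[C@@H](O[Si](C(C)C)(C(C)C)O[Si]7(C(C)C)C(C)C)[C@@H]2O7)cc1 | intermediate
22 | upper 3-O-acetyl, hexa-O-benzyl, lower 3,4-O-disiloxanediyl derivative of 25 | O(Cc6ccccc6)c1ccc([C@H]2Oc3c(cc([C@H]4c5ccc(OCc6ccccc6)c(OCc6ccccc6)c5O[C@@H](c5ccc(OCc6ccccc6)cc5)[C@@H]4OC(C)=O)c(OCc6ccccc6)c3OCc6ccccc6)[C@@H](O[Si](C(C)C)(C(C)C)O[Si]7(C(C)C)C(C)C)[C@@H]2O7)cc1 | intermediate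
23 | hexa-O-benzyl, lower 3,4-O-disiloxanediyl derivative of 25 | O(Cc6ccccc6)c1ccc([C@H]2Oc3c(cc([C@H]4c5ccc(OCc6ccccc6)c(OCc6ccccc6)c5O[C@@H](c5ccc(OCc6ccccc6)cc5)[C@@H]4O)c(OCc6ccccc6)c3OCc6ccccc6)[C@@H](O[Si](C(C)C)(C(C)C)O[Si]7(C(C)C)C(C)C)[C@@H]2O7)cc1 | intermediate
24 | hexa-O-benzyl ether of 25 | O(Cc6ccccc6)c1ccc([C@H]2Oc3c(cc([C@H]4c5ccc(OCc6ccccc6)c(OCc6ccccc6)c5O[C@@H](c5ccc(OCc6ccccc6)cc5)[C@@H]4O)c(OCc6ccccc6)c3OCc6ccccc6)[C@@H](O)[C@@H]2O)cc1 | intermediate
25 | (2R,3S,4R)-2-(4-hydroxyphenyl)-6-[(2S,3R,4S)-3,7,8-trihydroxy-2-(4-hydroxyphenyl)chroman-4-yl]chroman-3,4,7,8-tetrol | Oc1ccc([C@H]2Oc3c(cc([C@H]4c5ccc(O)c(O)c5O[C@@H](c5ccc(O)cc5)[C@@H]4O)c(O)c3O)[C@@H](O)[C@@H]2O)cc1 | target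

**Step count and risks**

Total step count: 16. Longest linear sequence: 13 steps (steps 1–8, then 12–16).

Steps most likely to fail:

Step 13. The cycloaddition may fail through reversed regiochemistry (O1 bonding to the acetoxy-bearing carbon), through acid-induced oligomerisation, E/Z isomerisation or acyl transfer of 17 outrunning the trapping of 21, or through poor facial discrimination by the catalyst on so large a quinone methide. The fallback makes the O1–C2 bond first with a preset stereocenter and then closes the C3–C4 bond by olefin metathesis, using known reaction types only. It sets out from 13 and 11. Phenol 13 is O-allylated with methyl (E)-3-[4-(benzyloxy)phenyl]prop-2-en-1-yl carbonate F1 (from the cinnamyl alcohol and methyl chloroformate, pyridine) under [Ir(cod)Cl]2/chiral phosphoramidite catalysis (branched-selective allylic etherification), giving the branched aryl allyl ether 3,4-bis(benzyloxy)-2-{[(1R)-1-(4-benzyloxyphenyl)prop-2-en-1-yl]oxy}benzaldehyde F2. Aryllithium 18, made from 11 as in step 12, adds to F2 to give the benzhydrol F3. Dess–Martin oxidation gives the benzophenone F4, and methylenation (Ph3P=CH2, THF) gives the 1,1-diarylethene F5. Ring-closing metathesis (second-generation Grubbs catalyst, toluene, 80 °C) closes upper ring C as the 4-aryl-2H-chromene F6. Hydroboration–oxidation (BH3·SMe2, THF; then NaOH, H2O2), anti to the C2 aryl group and with syn delivery of hydrogen to C4, should give the 2,3-trans-3,4-trans alcohol, and the route is rejoined at 23.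

Step 6. The ring closure may be diverted by 5-exo opening of the oxirane (aurone-type products), by 1,2-aryl shift, by solvolysis of the oxirane without cyclisation, or by partial formation of the 2,3-cis isomer.

Step 16. The hydrogenolysis may over-reduce the molecule (loss of the benzylic 4-hydroxyl of the lower unit, opening of a ring C ether bond) or stall before all six benzyl groups are gone. The fallback keeps the benzylic 4-oxygen silylated during hydrogenolysis and sets out from 23, before step 15. Hydrogenolysis (H2, Pd(OH)2/C, EtOAc/THF) with the disiloxane in place gives the hexaphenol F7. HF·pyridine (pyridine/THF, 0 °C) then removes the disiloxane, coming back to the route at 25.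

**Further compounds**

F1 | step 13 | methyl (E)-3-[4-(benzyloxy)phenyl]prop-2-en-1-yl carbonate | COC(=O)OC/C=C/c1ccc(OCc2ccccc2)cc1
F2 | step 13 | 3,4-bis(benzyloxy)-2-{[(1R)-1-(4-benzyloxyphenyl)prop-2-en-1-yl]oxy}benzaldehyde | O=Cc1ccc(OCc2ccccc2)c(OCc2ccccc2)c1O[C@@H](c1ccc(OCc2ccccc2)cc1)C=C
F3 | step 13 | benzhydrol from 18 and F2 (both carbinol epimers) | O(Cc6ccccc6)c1ccc([C@H]2Oc3c(cc(C(O)c4ccc(OCc6ccccc6)c(OCc6ccccc6)c4O[C@@H](c4ccc(OCc6ccccc6)cc4)C=C)c(OCc6ccccc6)c3OCc6ccccc6)[C@@H](O[Si](C(C)C)(C(C)C)O[Si]7(C(C)C)C(C)C)[C@@H]2O7)cc1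
F4 | step 13 | benzophenone from F3 | O(Cc6ccccc6)c1ccc([C@H]2Oc3c(cc(C(=O)c4ccc(OCc6ccccc6)c(OCc6ccccc6)c4O[C@@H](c4ccc(OCc6ccccc6)cc4)C=C)c(OCc6ccccc6)c3OCc6ccccc6)[C@@H](O[Si](C(C)C)(C(C)C)O[Si]7(C(C)C)C(C)C)[C@@H]2O7)cc1
F5 | step 13 | 1,1-diarylethene from F4 | O(Cc6ccccc6)c1ccc([C@H]2Oc3c(cc(C(=C)c4ccc(OCc6ccccc6)c(OCc6ccccc6)c4O[C@@H](c4ccc(OCc6ccccc6)cc4)C=C)c(OCc6ccccc6)c3OCc6ccccc6)[C@@H](O[Si](C(C)C)(C(C)C)O[Si]7(C(C)C)C(C)C)[C@@H]2O7)cc1
F6 | step 13 | 4-aryl-2H-chromene (upper flav-3-ene) from F5 | O(Cc6ccccc6)c1ccc([C@H]2Oc3c(cc(C4c5ccc(OCc6ccccc6)c(OCc6ccccc6)c5O[C@@H](c5ccc(OCc6ccccc6)cc5)C=4)c(OCc6ccccc6)c3OCc6ccccc6)[C@@H](O[Si](C(C)C)(C(C)C)O[Si]7(C(C)C)C(C)C)[C@@H]2O7)cc1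
F7 | step 16 | lower 3,4-O-(1,1,3,3-tetraisopropyldisiloxane-1,3-diyl) derivative of 25 | Oc1ccc([C@H]2Oc3c(cc([C@H]4c5ccc(O)c(O)c5O[C@@H](c5ccc(O)cc5)[C@@H]4O)c(O)c3O)[C@@H](O[Si](C(C)C)(C(C)C)O[Si]7(C(C)C)C(C)C)[C@@H]2O7)cc1
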